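**Plan**

1. Retrosynthesis: after the six phenol benzyl ethers, the O1–C2 bond of ring C is cut, which leads to a 2-hydroxyaryl benzylidene β-ketoester. Its C2=C3 bond (Knoevenagel, benzaldehyde) and the C3–CO2tBu bond of a removable activating ester (Claisen) lead back to a hexasubstituted acetophenone.
2. Next the aryl–CH2 bonds at C8 and C6 of ring A are cut (two Negishi couplings at iodides introduced one after the other), then the two aryl–CH2 bonds inside the side chain (iterative Suzuki–Miyaura coupling of benzylic chlorides with one formyl arylboronic acid).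
3. Forward: side-chain trimer (steps 1–6); phloroacetophenone bis-benzyl ether, iodination beside the one free hydroxyl and coupling of the trimer there (future C8); second iodination and coupling of the 2-(benzyloxy)benzyl group (future C6); then β-ketoester, benzylidene, closure of ring C (the only non-aromatic ring), decarboxylation, hydrogenolysis.
4. Enabling feature: ring A keeps exactly one free phenolic oxygen, on C8a beside the C8 side chain and ortho to the C4 ketone. The benzylidene carbon (C2) lies six atoms from it, so a 6-endo oxa-Michael addition closes ring C. Because the oxygen that becomes the C5 hydroxyl is benzylated, the same closure fixes which benzyl group ends at C6 and which at C8.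
5. Stereochemistry: the single stereocentre C2 (S) is set in that ring closure by a cinchona-derived bifunctional thiourea catalyst; no basic step follows, so it should not be lost by ring opening.

Key step: step 14

Assumption: the quinidine-derived thiourea is taken as the pseudoenantiomer that leads to the 2S series; should the sense prove opposite for this substrate, the quinine-derived catalyst replaces it without other change.

Abbreviations used in names: BB = 2-(benzyloxy)benzyl; TB = 2-(benzyloxy)-5-{2-(benzyloxy)-5-[2-(benzyloxy)benzyl]benzyl}benzyl (the tribenzylated side-chain group).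

**Step 1**
Reactants: 1 2-(benzyloxy)benzyl chloride; 2 [4-(benzyloxy)-3-formylphenyl]boronic acid
Product: 3 2-(benzyloxy)-5-[2-(benzyloxy)benzyl]benzaldehyde
Conditions: PdCl2(dppf) (3 mol %; dppf = 1,1'-bis(diphenylphosphino)ferrocene), Cs2CO3, THF/H2O 10:1, 75 °C
Reagents that add atoms: none
Why: Suzuki–Miyaura coupling of a benzylic chloride with an arylboronic acid is a standard diarylmethane synthesis, and the position of boron in 2 fixes the new methylene para to the benzyloxy group while the formyl group and benzyl ethers tolerate aqueous carbonate.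

**Step 2**
Reactants: 3 2-(benzyloxy)-5-[2-(benzyloxy)benzyl]benzaldehyde
Product: 4 {2-(benzyloxy)-5-[2-(benzyloxy)benzyl]phenyl}methanol
Conditions: NaBH4, MeOH/THF, 0 °C
Reagents that add atoms: none
Why: Borohydride reduction of an aryl aldehyde to the benzylic alcohol is chemoselective in the presence of aryl benzyl ethers and the diarylmethane unit.

**Step 3**
Reactants: 4 {2-(benzyloxy)-5-[2-(benzyloxy)benzyl]phenyl}methanol
Product: 5 1-(benzyloxy)-4-[2-(benzyloxy)benzyl]-2-(chloromethyl)benzene
Conditions: SOCl2, DMF (cat.), CH2Cl2, 0 °C to rt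
Reagents that add atoms: thionyl chloride, O=S(Cl)Cl
Why: Deoxychlorination of an electron-rich benzylic alcohol with thionyl chloride (via the chlorosulfite) is fast at low temperature and leaves the aryl benzyl ethers intact, giving the electrophile for the second coupling.

**Step 4**
Reactants: 5 1-(benzyloxy)-4-[2-(benzyloxy)benzyl]-2-(chloromethyl)benzene; 2 [4-(benzyloxy)-3-formylphenyl]boronic acid
Product: 6 2-(benzyloxy)-5-{2-(benzyloxy)-5-[2-(benzyloxy)benzyl]benzyl}benzaldehyde
Conditions: PdCl2(dppf) (3 mol %), Cs2CO3, THF/H2O 10:1, 75 °C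
Reagents that add atoms: none
Why: A second Suzuki–Miyaura benzyl–aryl coupling of the same type adds the third ring, again with the methylene para to the benzyloxy group of the new ring, which completes the ortho/para-linked chain.

**Step 5**
Reactants: 6 2-(benzyloxy)-5-{2-(benzyloxy)-5-[2-(benzyloxy)benzyl]benzyl}benzaldehyde
Product: 7 (2-(benzyloxy)-5-{2-(benzyloxy)-5-[2-(benzyloxy)benzyl]benzyl}phenyl)methanol
Conditions: NaBH4, MeOH/THF, 0 °C
Reagents that add atoms: none
Why: Borohydride reduction of the aryl aldehyde as in step 2, with no other reducible group present.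

**Step 6**
Reactants: 7 (2-(benzyloxy)-5-{2-(benzyloxy)-5-[2-(benzyloxy)benzyl]benzyl}phenyl)methanol
Product: 8 1-(benzyloxy)-4-{2-(benzyloxy)-5-[2-(benzyloxy)benzyl]benzyl}-2-(chloromethyl)benzene (TB chloride)
Conditions: SOCl2, DMF (cat.), CH2Cl2, 0 °C to rt
Reagents that add atoms: thionyl chloride, O=S(Cl)Cl
Why: Deoxychlorination as in step 3 gives the benzylic chloride, the preferred halide for clean zinc insertion with little homocoupling.

**Step 7**
Reactants: 9 1-(2,4,6-trihydroxyphenyl)ethanone
Product: 10 1-[2,4-bis(benzyloxy)-6-hydroxyphenyl]ethanone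
Conditions: BnBr (2.1 equiv), K2CO3, DMF, rt
Reagents that add atoms: benzyl bromide, BrCc1ccccc1
Why: Williamson O-benzylation of phloroacetophenone stops at the bis-ether because the remaining ortho hydroxyl is hydrogen-bonded to the acetyl carbonyl and is the least nucleophilic, which differentiates the oxygen that will close ring C from the one that becomes the C5 hydroxyl.

**Step 8**
Reactants: 10 1-[2,4-bis(benzyloxy)-6-hydroxyphenyl]ethanone
Product: 11 1-[4,6-bis(benzyloxy)-2-hydroxy-3-iodophenyl]ethanone
Conditions: NIS (1.0 equiv), CH2Cl2, 0 °C to rt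
Reagents that add atoms: N-iodosuccinimide, O=C1CCC(=O)N1I
Why: Electrophilic aromatic iodination of the chelated phenol is expected ortho to the free hydroxyl, at the position flanked by only one benzyloxy group and not at the one between two, in line with the usual ortho-to-hydroxyl halogenation of 2-hydroxy-4,6-dialkoxyacetophenones; the site is to be confirmed by HMBC and NOE before going on.

**Step 9**
Reactants: 8 TB chloride; 11 1-[4,6-bis(benzyloxy)-2-hydroxy-3-iodophenyl]ethanone
Product: 13 1-[4,6-bis(benzyloxy)-2-hydroxy-3-(TB)phenyl]ethanone, via TB zinc chloride 12 (not isolated)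
Conditions: 8, Zn dust, LiCl, THF, 25 °C; then slow addition to 11, Pd(OAc)2 (2 mol %), SPhos (4 mol %), THF, 25 °C
Reagents that add atoms: none
Why: Negishi coupling, in which LiCl-assisted zinc insertion gives a benzylzinc chloride that tolerates the ketone and is protonated only slowly by the phenol, so that with Pd(OAc)2/SPhos it should couple with the hindered aryl iodide first and join the side chain to the carbon beside the free hydroxyl (the future C8).

**Step 10**
Reactants: 13 1-[4,6-bis(benzyloxy)-2-hydroxy-3-(TB)phenyl]ethanone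
Product: 14 1-[4,6-bis(benzyloxy)-2-hydroxy-5-iodo-3-(TB)phenyl]ethanone
Conditions: NIS (1.05 equiv), CH2Cl2/MeCN, 0 °C
Reagents that add atoms: N-iodosuccinimide, O=C1CCC(=O)N1I
Why: The only unsubstituted position of the phloroglucinol ring (para to the free hydroxyl, ortho to two benzyloxy groups) is far more nucleophilic than the mono-oxygenated rings of the side chain, so NIS without acid should iodinate there selectively.

**Step 11**
Reactants: 1 2-(benzyloxy)benzyl chloride; 14 1-[4,6-bis(benzyloxy)-2-hydroxy-5-iodo-3-(TB)phenyl]ethanone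
Product: 16 1-[4,6-bis(benzyloxy)-2-hydroxy-5-(BB)-3-(TB)phenyl]ethanone, via 2-(benzyloxy)benzylzinc chloride 15 (not isolated)
Conditions: 1, Zn dust, LiCl, THF, 25 °C; then 14, Pd(OAc)2 (2 mol %), SPhos (4 mol %), THF, 25 to 40 °C
Reagents that add atoms: none
Why: A second Negishi coupling of the same type, in which the inexpensive benzylzinc reagent can be used in excess to drive coupling at the iodide flanked by two benzyloxy groups, completes the hexasubstituted ring with the two different benzyl groups in defined positions.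

**Step 12**
Reactants: 16 1-[4,6-bis(benzyloxy)-2-hydroxy-5-(BB)-3-(TB)phenyl]ethanone
Product: 17 tert-butyl 3-[4,6-bis(benzyloxy)-2-hydroxy-5-(BB)-3-(TB)phenyl]-3-oxopropanoate
Conditions: LiN(SiMe3)2 (3.3 equiv), THF, −78 °C; Boc2O, −78 to 0 °C; cold 1 M HCl quench
Reagents that add atoms: di-tert-butyl dicarbonate, CC(C)(C)OC(=O)OC(=O)OC(C)(C)C
Why: Claisen-type C-acylation, in which excess base forms the phenoxide–enolate dianion of the methyl ketone, the enolate carbon attacks Boc2O and the more acidic β-ketoester is held as its enolate, which installs the removable tert-butyl ester that will activate C3.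

**Step 13**
Reactants: 17 tert-butyl 3-[4,6-bis(benzyloxy)-2-hydroxy-5-(BB)-3-(TB)phenyl]-3-oxopropanoate; 18 benzaldehyde
Product: 19 tert-butyl 2-[4,6-bis(benzyloxy)-2-hydroxy-5-(BB)-3-(TB)benzoyl]-3-phenylprop-2-enoate (alkene geometry not controlled; either isomer or a mixture is carried on)
Conditions: piperidine (10 mol %), AcOH (10 mol %), 4 Å molecular sieves, toluene, rt
Reagents that add atoms: none
Why: Knoevenagel condensation of the active methylene of the β-ketoester with benzaldehyde under piperidinium acetate catalysis gives the benzylidene β-ketoester, and room temperature with sieves is chosen over reflux to keep the free phenol from adding to the new alkene before the chiral catalyst is present.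

**Step 14**
Reactants: 19 tert-butyl 2-[4,6-bis(benzyloxy)-2-hydroxy-5-(BB)-3-(TB)benzoyl]-3-phenylprop-2-enoate
Product: 21 (2S)-5,7-bis(benzyloxy)-6-(BB)-2-phenyl-8-(TB)chroman-4-one, via tert-butyl flavanone-3-carboxylate 20 (not isolated)
Conditions: quinidine-derived thiourea N-[3,5-bis(trifluoromethyl)phenyl]-N'-[(9R)-6'-methoxycinchonan-9-yl]thiourea (10 mol %), toluene, −25 °C; then TsOH·H2O (1 equiv), 80 °C
Reagents that add atoms: none
Why: Intramolecular oxa-Michael addition under bifunctional catalysis: the quinuclidine nitrogen deprotonates the only free phenol (the oxygen on C8a, ortho to the aroyl carbon) while the thiourea N–H pair binds the 1,3-dicarbonyl unit, and the phenoxide adds to the benzylidene carbon to form the O1–C2 bond. The closest known reaction type is the cinchona-thiourea-catalysed cyclisation of 2-hydroxyaryl alkylidene β-ketoesters to 3-carboxyflavanones with acid-mediated decarboxylation in the same flask. Ring C closes in the 6-endo-trig mode, the only one open to an enone whose β-carbon is six atoms from the oxygen. The new stereocentre C2 is set under catalyst control, the chiral ion pair exposing one face of the benzylidene carbon so that 2S should result, while C3 is not a lasting stereocentre because TsOH then cleaves the tert-butyl ester and the β-keto acid loses CO2 to leave the C3 methylene. The step needs regioselectivity between the two oxygens flanking the ketone and enantioselectivity without later erosion: the first is secured because the oxygen that becomes the C5 hydroxyl is a benzyl ether, so that only the oxygen beside the C8 side chain can close, and the second because decarboxylation runs under acid, where retro-oxa-Michael opening is suppressed.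

**Step 15**
Reactants: 21 (2S)-5,7-bis(benzyloxy)-6-(BB)-2-phenyl-8-(TB)chroman-4-one
Product: 22 sarmentosumin A
Conditions: H2 (1 atm), Pd/C (10 wt %), EtOAc/MeOH, rt
Reagents that add atoms: none
Why: Catalytic hydrogenolysis cleaves all six aryl benzyl ethers under neutral conditions in which the C4 ketone and the C2 stereocentre should be untouched, and the reaction is stopped at full debenzylation to avoid hydrogenolysis of the benzylic C2–O1 bond.

**Compound list**

1 | 2-(benzyloxy)benzyl chloride | ClCc1ccccc1OCc1ccccc1 | starting material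
2 | [4-(benzyloxy)-3-formylphenyl]boronic acid | O=Cc1cc(B(O)O)ccc1OCc1ccccc1 | starting material
3 | 2-(benzyloxy)-5-[2-(benzyloxy)benzyl]benzaldehyde | O=Cc1cc(Cc2ccccc2OCc2ccccc2)ccc1OCc1ccccc1 | intermediate
4 | {2-(benzyloxy)-5-[2-(benzyloxy)benzyl]phenyl}methanol | OCc1cc(Cc2ccccc2OCc2ccccc2)ccc1OCc1ccccc1 | intermediate
5 | 1-(benzyloxy)-4-[2-(benzyloxy)benzyl]-2-(chloromethyl)benzene | ClCc1cc(Cc2ccccc2OCc2ccccc2)ccc1OCc1ccccc1 | intermediate
6 | 2-(benzyloxy)-5-{2-(benzyloxy)-5-[2-(benzyloxy)benzyl]benzyl}benzaldehyde | O=Cc1cc(Cc2cc(Cc3ccccc3OCc3ccccc3)ccc2OCc2ccccc2)ccc1OCc1ccccc1 | intermediate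
7 | (2-(benzyloxy)-5-{2-(benzyloxy)-5-[2-(benzyloxy)benzyl]benzyl}phenyl)methanol | OCc1cc(Cc2cc(Cc3ccccc3OCc3ccccc3)ccc2OCc2ccccc2)ccc1OCc1ccccc1 | intermediate
8 | TB chloride, 1-(benzyloxy)-4-{2-(benzyloxy)-5-[2-(benzyloxy)benzyl]benzyl}-2-(chloromethyl)benzene | ClCc1cc(Cc2cc(Cc3ccccc3OCc3ccccc3)ccc2OCc2ccccc2)ccc1OCc1ccccc1 | intermediate
9 | 1-(2,4,6-trihydroxyphenyl)ethanone | CC(=O)c1c(O)cc(O)cc1O | starting material
10 | 1-[2,4-bis(benzyloxy)-6-hydroxyphenyl]ethanone | CC(=O)c1c(O)cc(OCc2ccccc2)cc1OCc1ccccc1 | intermediate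
11 | 1-[4,6-bis(benzyloxy)-2-hydroxy-3-iodophenyl]ethanone | CC(=O)c1c(O)c(I)c(OCc2ccccc2)cc1OCc1ccccc1 | intermediate
12 | TB zinc chloride (benzylzinc chloride from 8) | Cl[Zn]Cc1cc(Cc2cc(Cc3ccccc3OCc3ccccc3)ccc2OCc2ccccc2)ccc1OCc1ccccc1 | intermediate (not isolated)
13 | 1-[4,6-bis(benzyloxy)-2-hydroxy-3-(TB)phenyl]ethanone | CC(=O)c1c(O)c(Cc2cc(Cc3cc(Cc4ccccc4OCc4ccccc4)ccc3OCc3ccccc3)ccc2OCc2ccccc2)c(OCc2ccccc2)cc1OCc1ccccc1 | intermediate
14 | 1-[4,6-bis(benzyloxy)-2-hydroxy-5-iodo-3-(TB)phenyl]ethanone | CC(=O)c1c(O)c(Cc2cc(Cc3cc(Cc4ccccc4OCc4ccccc4)ccc3OCc3ccccc3)ccc2OCc2ccccc2)c(OCc2ccccc2)c(I)c1OCc1ccccc1 | intermediate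
15 | 2-(benzyloxy)benzylzinc chloride | Cl[Zn]Cc1ccccc1OCc1ccccc1 | intermediate (not isolated)
16 | 1-[4,6-bis(benzyloxy)-2-hydroxy-5-(BB)-3-(TB)phenyl]ethanone | CC(=O)c1c(O)c(Cc2cc(Cc3cc(Cc4ccccc4OCc4ccccc4)ccc3OCc3ccccc3)ccc2OCc2ccccc2)c(OCc2ccccc2)c(Cc2ccccc2OCc2ccccc2)c1OCc1ccccc1 | intermediate
17 | tert-butyl 3-[4,6-bis(benzyloxy)-2-hydroxy-5-(BB)-3-(TB)phenyl]-3-oxopropanoate | CC(C)(C)OC(=O)CC(=O)c1c(O)c(Cc2cc(Cc3cc(Cc4ccccc4OCc4ccccc4)ccc3OCc3ccccc3)ccc2OCc2ccccc2)c(OCc2ccccc2)c(Cc2ccccc2OCc2ccccc2)c1OCc1ccccc1 | intermediate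
18 | benzaldehyde | O=Cc1ccccc1 | starting material
19 | tert-butyl 2-[4,6-bis(benzyloxy)-2-hydroxy-5-(BB)-3-(TB)benzoyl]-3-phenylprop-2-enoate (alkene geometry open) | CC(C)(C)OC(=O)C(=Cc1ccccc1)C(=O)c1c(O)c(Cc2cc(Cc3cc(Cc4ccccc4OCc4ccccc4)ccc3OCc3ccccc3)ccc2OCc2ccccc2)c(OCc2ccccc2)c(Cc2ccccc2OCc2ccccc2)c1OCc1ccccc1 | intermediate
20 | tert-butyl (2S)-5,7-bis(benzyloxy)-6-(BB)-4-oxo-2-phenyl-8-(TB)chromane-3-carboxylate (C3 epimers) | O=C1C(C(=O)OC(C)(C)C)[C@@H](c2ccccc2)Oc2c(Cc3cc(Cc4cc(Cc5ccccc5OCc5ccccc5)ccc4OCc4ccccc4)ccc3OCc3ccccc3)c(OCc3ccccc3)c(Cc3ccccc3OCc3ccccc3)c(OCc3ccccc3)c21 | intermediate (not isolated)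
21 | (2S)-5,7-bis(benzyloxy)-6-(BB)-2-phenyl-8-(TB)chroman-4-one | O=C1C[C@@H](c2ccccc2)Oc2c(Cc3cc(Cc4cc(Cc5ccccc5OCc5ccccc5)ccc4OCc4ccccc4)ccc3OCc3ccccc3)c(OCc3ccccc3)c(Cc3ccccc3OCc3ccccc3)c(OCc3ccccc3)c21 | intermediate
22 | sarmentosumin A, (2S)-5,7-dihydroxy-6-(2-hydroxybenzyl)-8-{2-hydroxy-5-[2-hydroxy-5-(2-hydroxybenzyl)benzyl]benzyl}-2-phenylchroman-4-one | O=C1C[C@@H](c2ccccc2)Oc2c(Cc3cc(Cc4cc(Cc5ccccc5O)ccc4O)ccc3O)c(O)c(Cc3ccccc3O)c(O)c21 | target

**Totals and risks**

Total step count: 15. Longest linear sequence: 13 (steps 1–6, then 9–15); steps 7–8 form the short branch that joins at step 9.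

Steps most likely to fail:

1. Step 14. The phenoxide is flanked by the large C8 side chain, so face discrimination by the catalyst may be poor, or an uncatalysed background closure may compete; either would lower the enantiomeric purity of 21. Fallback: set C2 by carbon–carbon instead of carbon–oxygen bond formation. Setting out from 16, condensation with N,N-dimethylformamide dimethyl acetal (toluene, 100 °C) should give the enaminone (E)-1-[4,6-bis(benzyloxy)-2-hydroxy-5-(BB)-3-(TB)phenyl]-3-(dimethylamino)prop-2-en-1-one F1. Brief treatment with aqueous HCl in CH2Cl2 should close it, with loss of dimethylamine, to the chromone 5,7-bis(benzyloxy)-6-(BB)-8-(TB)-4H-chromen-4-one F2. Asymmetric conjugate addition of phenylboronic acid to F2, catalysed by Pd(OCOCF3)2 and the tert-butyl pyridine-oxazoline ligand of the handedness that gives the 2S series (NH4PF6, H2O, 1,2-dichloroethane, 60 °C), returns to the route at 21.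

2. Step 13. The free phenol may add to the very electrophilic benzylidene β-ketoester during the amine-catalysed condensation (premature, racemic ring closure), or the condensation may stall at the hindered ketoester. Fallback: drop the ester activation. Setting out from 16, Claisen–Schmidt condensation with 18 (KOH, EtOH/THF, rt) should give the isolable chalcone (E)-1-[4,6-bis(benzyloxy)-2-hydroxy-5-(BB)-3-(TB)phenyl]-3-phenylprop-2-en-1-one F3. Direct cyclisation of this unactivated 2'-hydroxychalcone with the same cinchona thiourea (toluene, rt to 50 °C) returns to the route at 21, bypassing 17, 19 and 20.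

3. Step 8. Iodination may take place at the position between the two benzyloxy groups (para to the hydroxyl) instead of beside the hydroxyl, which would misplace the side chain. Fallback: reverse the order of the two couplings. Setting out from 10, the isomeric iodide 1-[2,4-bis(benzyloxy)-6-hydroxy-3-iodophenyl]ethanone F4 is coupled first with zinc reagent 15 (Pd(OAc)2, SPhos, THF) to give 1-[2,4-bis(benzyloxy)-3-(BB)-6-hydroxyphenyl]ethanone F5. NIS iodination of the one remaining ring position, now necessarily beside the hydroxyl, gives 1-[2,4-bis(benzyloxy)-3-(BB)-6-hydroxy-5-iodophenyl]ethanone F6. Negishi coupling of F6 with zinc reagent 12 returns to the route at 16.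

**Further compounds**

F1 | step 14 | (E)-1-[4,6-bis(benzyloxy)-2-hydroxy-5-(BB)-3-(TB)phenyl]-3-(dimethylamino)prop-2-en-1-one | CN(C)/C=C/C(=O)c1c(O)c(Cc2cc(Cc3cc(Cc4ccccc4OCc4ccccc4)ccc3OCc3ccccc3)ccc2OCc2ccccc2)c(OCc2ccccc2)c(Cc2ccccc2OCc2ccccc2)c1OCc1ccccc1
F2 | step 14 | 5,7-bis(benzyloxy)-6-(BB)-8-(TB)-4H-chromen-4-one | O=c1ccoc2c(Cc3cc(Cc4cc(Cc5ccccc5OCc5ccccc5)ccc4OCc4ccccc4)ccc3OCc3ccccc3)c(OCc3ccccc3)c(Cc3ccccc3OCc3ccccc3)c(OCc3ccccc3)c12
F3 | step 13 | (E)-1-[4,6-bis(benzyloxy)-2-hydroxy-5-(BB)-3-(TB)phenyl]-3-phenylprop-2-en-1-one | O=C(/C=C/c1ccccc1)c1c(O)c(Cc2cc(Cc3cc(Cc4ccccc4OCc4ccccc4)ccc3OCc3ccccc3)ccc2OCc2ccccc2)c(OCc2ccccc2)c(Cc2ccccc2OCc2ccccc2)c1OCc1ccccc1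
F4 | step 8 | 1-[2,4-bis(benzyloxy)-6-hydroxy-3-iodophenyl]ethanone | CC(=O)c1c(O)cc(OCc2ccccc2)c(I)c1OCc1ccccc1
F5 | step 8 | 1-[2,4-bis(benzyloxy)-3-(BB)-6-hydroxyphenyl]ethanone | CC(=O)c1c(O)cc(OCc2ccccc2)c(Cc2ccccc2OCc2ccccc2)c1OCc1ccccc1
F6 | step 8 | 1-[2,4-bis(benzyloxy)-3-(BB)-6-hydroxy-5-iodophenyl]ethanone | CC(=O)c1c(O)c(I)c(OCc2ccccc2)c(Cc2ccccc2OCc2ccccc2)c1OCc1ccccc1
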